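How much target stands after 8.0 min as partner A is raised, and where does the row turn? Each of the flasks below gets the same partner B and protic impurity, and differs in partner A.

the same everywhere: substrate 10 mM
- summer: partner A 0.83 equiv; partner B 4 equiv; protic impurity 10 mM; run made earlier
- autumn: partner A 2.6 equiv; partner B 4 equiv; protic impurity 10 mM; run made earlier
- theta: partner A 0.600 equiv; partner B 4.00 equiv; protic impurity 10.0 mM; time 8.0 min
- eta: partner A 1.00 equiv; partner B 4.00 equiv; protic impurity 10.0 mM; time 8.0 min
- delta: partner A 1.50 equiv; partner B 4.00 equiv; protic impurity 10.0 mM; time 8.0 min
- epsilon: partner A 2.00 equiv; partner B 4.00 equiv; protic impurity 10.0 mM; time 8.0 min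

| run | time / min | target / % |
|---|---|---|
| summer | 0.500 | 13.7 |
| summer | 1.33 | 36.0 |
| summer | 2.50 | 52.4 |
| summer | 4.00 | 64.6 |
| summer | 6.00 | 73.3 |
| autumn | 1.00 | 26.0 |
| autumn | 2.50 | 39.4 |
| autumn | 3.00 | 40.9 |
| autumn | 5.00 | 47.7 |
| autumn | 6.00 | 51.1 |

(readings scatter by 1 percentage point)

* amount of target at the end, in percent of the substrate charged for theta, eta, delta, epsilon, in this order
* how the row runs (falls all the way / rises, then falls / falls, then rises / hardly changes / rises all the way)

- the numbers in the tables scatter by 1 percentage point (one standard deviation)
- "hardly changes" means that all values lie within two and a half points (for a concentration: within two and a half percent of the largest)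

We keep a ledger of partner A, taking one partner A per target as our assumption. The first entry is what the target peak holds. The second is what it does not hold, read at each run's last reading.

| run | partner A charged | in target | not in target |
|---|---|---|---|
| summer | 8.30 mM | 7.33 mM | 0.970 mM |
| autumn | 26.0 mM | 5.11 mM | 20.9 mM |

Autumn was charged with more partner A yet books less target at 6.00 min, so in these two runs, with the other charges equal, extra partner A goes with slower growth of target. To measure this we use one number, the run's clock, an apparent pseudo-first-order constant: minus the natural logarithm of the part of the substrate charged that is not in target, divided by the time. Summer reads 0.220 min⁻¹ and autumn reads 0.119 min⁻¹.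

Our reckoning lets the clock fall on a straight line in equivalents between these two readings, and then caps target at the partner A charged. Theta's ceiling, 60.0 %, lies below the 82.8 % that summer's clock offers, so the ceiling is what we book. For eta, delta and epsilon the line estimates clocks of 0.210 min⁻¹, 0.182 min⁻¹ and 0.153 min⁻¹, which give estimates of 81.4 %, 76.7 % and 70.7 %.

The forecast gives 57 %, 80 %, 74 % and 65 %, so rises, then falls, on the grounds that “Excess A therefore sets off some time-dependent deactivation”. Our numbers stand higher at eta, delta and epsilon, with the same shape.

The flasks give 59.8 %, 81.6 %, 77.6 % and 68.8 %: rises, then falls.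

    substrate + partner B → open intermediate (k = 0.236 M⁻¹ s⁻¹)
    partner B + partner A → second intermediate (k = 1.66 M⁻¹ s⁻¹)
    open intermediate + second intermediate → target (k = 37.5 M⁻¹ s⁻¹)
    2 open intermediate → homo product (k = 26.5 M⁻¹ s⁻¹)
    partner B + protic impurity → quenched reagent (k = 0.270 M⁻¹ s⁻¹)

In theta at 8.00 min, with partner A at 0 %, open intermediate goes to target at 0.060 of the rate at which it goes to homo product. Target in theta stands at 60.0 % at 80.0 min, while homo product climbs from 27.7 % to 39.9 %. Read back from the end values, eta's clock is 0.212 min⁻¹ and epsilon's is 0.146 min⁻¹, against summer's 0.220 min⁻¹. In epsilon's ledger, c(second intermediate) holds 13.1 mM of the 20.0 mM of partner A charged.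

The numbers in the tables were generated by integration from invented constants; noise was put on by code.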